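**Compound numbers used throughout:** 1 = 1,12-dibromododecane; 2 = triphenylphosphine; 3 = dodecane-1,12-diylbis(triphenylphosphonium) dibromide; 4 = 3,5-bis(benzyloxy)benzaldehyde; 5 = the bis-ylide from 3; 6 = (1Z,13Z)-1,14-bis[3,5-bis(benzyloxy)phenyl]tetradeca-1,13-diene; 7 = 1,14-bis[3,5-bis(benzyloxy)phenyl]tetradecane; 8 = bisnorstriatol.

## Analysis of the target

Bisnorstriatol (8, C26H38O4) is an achiral, twofold-symmetric molecule in which two benzene-1,3-diol rings (ring A and ring B) are each joined through C5 to one end of an unbranched, saturated chain of fourteen carbons (C1 to C14). It has no stereocentre and no double bond outside the arenes, so stereocontrol is not an issue and any unsaturation used to assemble the chain can be removed by hydrogenation without consequence. The sensitive groups are the four free phenols: the 1,3-dihydroxylated rings are very electron-rich at C2, C4 and C6, oxidise in air under basic conditions, quench carbanions and make the product polar. They are therefore best carried in masked form and released last under neutral conditions. The difficulty is one of economy and positional control rather than complexity: the chain sits meta to both oxygens of each ring, a position that electrophilic alkylation or acylation of a 1,3-dioxygenated benzene cannot reach, so the 1,3,5-pattern has to be bought with a one-carbon handle already at C5. In addition, every bond-forming event has to go to completion at both ends of a symmetric molecule. The strategy rests on C1 and C14, the benzylic methylenes on C5 of ring A and ring B, whose bonds C1–C2 and C13–C14 are equivalent by symmetry. Each of these bonds can be read as the union of an aryl aldehyde carbon with a phosphorus ylide carbon at the end of a C12 unit, and the alkene that this union leaves behind is erased later.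

## Retrosynthetic reasoning

**From 8 back to 6 (through 7).** No skeletal bond is cut. The four O–H groups of 8 are traced back to O-benzyl ethers, and the C1–C2 and C13–C14 single bonds to double bonds, which gives diene 6. The saturated tetrabenzyl ether 7 lies between the two. Benzyl is chosen as the phenol mask because the catalytic hydrogenation that saturates the two alkenes also cleaves aryl benzyl ethers. Deprotection then costs no separate step, and the electron-rich free phenols never meet a Lewis acid. The forward reaction must saturate two styrene-type double bonds and cleave four benzylic C–O bonds in one operation.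

**From 6 back to 5 (made from 3) and two molecules of 4.** The C1=C2 and C13=C14 double bonds are cut. This site is chosen because it lies directly next to the arenes. One piece is then an aldehyde, 4, that already carries the correct meta oxygen pattern and can be bought. The other is a plain linear C12 unit functionalised only at its two ends. A cut deeper in the chain would require aryl-alkyl fragments to be prepared first, and those would need a benzylic C–C bond formation of their own. The gain is that both rings and the whole C14 tether are joined in one operation that forms two C–C bonds. The forward reaction has to go to completion at both termini and consumes one molecule of 4 at each. Alkene geometry is of no concern, because the next step removes it.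

**From 3 back to 1 and two molecules of 2.** The two C–P bonds are cut. The forward reaction is a twofold quaternisation of the phosphine 2 by the primary dibromide 1. It needs only to be driven to the bis-salt and to deliver dry material.

## Alternatives that were turned down

Alternative 1: both arenes built by cycloaddition.
- Disconnection: each ring is taken apart into a four-carbon oxygenated diene and the two alkyne carbons of an ynoate. The C14 chain then pre-exists as the spacer of dimethyl icosa-2,18-diynedioate A3.
- Forward key step: on heating, the ynoate at each end of A3 takes up one molecule of 1,3-dimethoxy-1-(trimethylsilyloxy)buta-1,3-diene A2. The polarisation of both partners places the CH2 end of the diene on the alkyne carbon that carries the chain and the ketene-acetal end on the one that carries the ester. Expulsion of methanol from each adduct aromatises it and should give dimethyl 6,6'-(tetradecane-1,14-diyl)bis(2-hydroxy-4-methoxybenzoate) A1.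
- For: the meta relationship between oxygens and chain comes from the polarisation of the cycloaddition and does not depend on any purchasable arene. On this point it is stronger than the chosen route, and it would be preferred if the rings carried a substitution pattern that cannot be bought.
- Against: here the ring is a commodity, so constructing it gains nothing. A3 and A2 both have to be prepared, A3 from a long α,ω-diyne that is itself not a staple, and A2 is moisture-sensitive. β-Alkyl ynoates are sluggish dienophiles, so forcing temperatures are needed at both ends while A2 degrades. A1 also carries two ester carbons and two O-methyl groups that the target lacks, so saponification, twofold decarboxylation and ether cleavage must follow.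
- Comparison: the count comes to roughly eight operations against three. The chosen route offers brevity and catalogue building blocks in place of independence from the arene supply.

Alternative 2: a central two-carbon linchpin alkylated at both ends.
- Disconnection: C6–C7 and C8–C9, on either side of a central C7≡C8 triple bond.
- Forward key step: acetylene A6 is converted into its lithium acetylide and alkylated at both carbons in one flask, each time by 1-(6-bromohexyl)-3,5-dimethoxybenzene A5. This should give 1,14-bis(3,5-dimethoxyphenyl)tetradec-7-yne A4. Hydrogenation of A4 and ether cleavage follow.
- For: the C–C bonds are made far from the arenes by dependable acetylide substitution at primary carbon. The triple bond of A4 hydrogenates as cleanly as the alkenes of the chosen route, so on the end-game the two are equal.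
- Against: A5 is not a catalogue compound. Its aryl–CH2 bond has to be made first, so the benzylic bond problem is only moved into a fragment synthesis of at least three steps. The second alkylation, in which the acetylide that already bears one chain meets another molecule of A5, competes with elimination. Dosing the gas A6 for a symmetric double alkylation is awkward. The methyl ethers need a separate dealkylation step.
- Comparison: at least six steps. The chosen route attaches the chain at the benzylic carbon directly, using a purchased aldehyde.

Alternative 3: copper-catalysed sp3–sp3 coupling around a C6 core.
- Disconnection: C4–C5 and C10–C11, both sp3–sp3 bonds.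
- Forward key step: the Grignard reagent 4-(3,5-dimethoxyphenyl)butylmagnesium bromide A8 is joined, once at each end, to 1,6-dibromohexane A9 with the copper catalyst Li2CuCl4 A10. This should give 1,14-bis(3,5-dimethoxyphenyl)tetradecane A7.
- For: the saturated skeleton is obtained directly, with no alkene and no hydrogenation. In redox economy this is stronger than the chosen route. Primary–primary coupling under cuprate catalysis is well established, and A10 is needed only in catalytic amount.
- Against: A8 comes from a bromide that is not commercial and that again requires a benzylic C–C bond-forming sequence. Twofold coupling to A9 is accompanied by half-coupled material, by homocoupling of A8 and by protonated A8, all non-polar and close to A7 on silica. A7 then still needs a separate dealkylation of four methyl ethers.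
- Comparison: at least six steps against three. In the chosen route the by-products are polar or ionic and separate easily from the neutral diene.

Key step: step 2

Remark on the chemistry: 6 is drawn Z,Z as the major isomer expected from a non-stabilised ylide under lithium-free conditions; any E alkene that forms converges on the same product in step 3.

## Route

Step 1
Reactants: 1 1,12-dibromododecane; 2 triphenylphosphine
Product: 3 dodecane-1,12-diylbis(triphenylphosphonium) dibromide
Conditions: 2 (2.3 equiv), MeCN, reflux, 48 h; trituration with Et2O, drying in vacuo at 80 °C
Reagents that add atoms: triphenylphosphine (second molecule of 2), c1ccc(cc1)P(c1ccccc1)c1ccccc1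
Why: Twofold SN2 quaternisation of a tertiary phosphine by a primary alkyl bromide, one molecule of 2 being taken up at each end of 1; the two termini are ten methylenes apart, so the first cationic centre should not retard the second, and the insoluble bis-salt can be freed from excess 2 by washing.

Step 2
Reactants: 3 dodecane-1,12-diylbis(triphenylphosphonium) dibromide; 4 3,5-bis(benzyloxy)benzaldehyde
Product: 6 (1Z,13Z)-1,14-bis[3,5-bis(benzyloxy)phenyl]tetradeca-1,13-diene, via bis-ylide 5 (not isolated)
Conditions: NaN(SiMe3)2 (2.0 equiv), THF, 0 °C to rt; then 4 (2.2 equiv), −78 °C to rt
Reagents that add atoms: 3,5-bis(benzyloxy)benzaldehyde (second molecule of 4), O=Cc1cc(OCc2ccccc2)cc(OCc2ccccc2)c1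
Why: NaN(SiMe3)2 removes one proton next to each phosphonium centre of 3 and gives the lithium-free, non-stabilised bis-ylide 5. Each ylide carbon then adds to the carbonyl group of one molecule of 4, so that two molecules of 4 are consumed, and each oxaphosphetane formed undergoes cycloreversion to a C=C double bond (C1=C2 and C13=C14) and triphenylphosphine oxide, which carries away the aldehyde oxygen. This is the Wittig olefination of an aromatic aldehyde with an alkylidenetriphenylphosphorane, in the two-directional form known for α,ω-bis-phosphonium salts. No ring is closed and no stereocentre is created. The only selectivity the step needs is complete conversion at both termini: the two ylide carbons are insulated by ten methylenes and react independently, the chain offers them no internal electrophile, and 4 has no α-hydrogen, so neither enolisation nor aldol chemistry can divert ylide or base. The benzyl ethers are inert to the ylide and to the silylamide. Kinetic control in the absence of lithium should favour the Z alkene at each end, but the geometry has no bearing on the route because step 3 saturates both double bonds. Two equivalents of base and no more avoid free silylamide, which could add to 4, and the small excess of 4 ensures that the second ylide terminus is captured, after which the neutral diene 6 should separate readily on silica from the polar phosphine oxide and from charged, half-reacted material.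

Step 3
Reactants: 6 (1Z,13Z)-1,14-bis[3,5-bis(benzyloxy)phenyl]tetradeca-1,13-diene
Product: 8 bisnorstriatol, via saturated tetrabenzyl ether 7 (not isolated)
Conditions: H2 (1 atm), 10% Pd/C, THF–MeOH (1:1), rt
Reagents that add atoms: none
Why: Heterogeneous catalytic hydrogenation saturates the two disubstituted styrene-type alkenes first, and hydrogenolysis of the four aryl benzyl ether C–O bonds follows on the same catalyst; the arenes and free phenols are inert at this pressure, and the only by-product is volatile toluene, so the polar tetraphenol should be obtained by filtration and evaporation.

## Compound list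

1 | 1,12-dibromododecane | BrCCCCCCCCCCCCBr | starting material
2 | triphenylphosphine | c1ccc(cc1)P(c1ccccc1)c1ccccc1 | starting material
3 | dodecane-1,12-diylbis(triphenylphosphonium) dibromide | [Br-].[Br-].c1ccc(cc1)[P+](CCCCCCCCCCCC[P+](c1ccccc1)(c1ccccc1)c1ccccc1)(c1ccccc1)c1ccccc1 | intermediate
4 | 3,5-bis(benzyloxy)benzaldehyde | O=Cc1cc(OCc2ccccc2)cc(OCc2ccccc2)c1 | starting material
5 | dodecane-1,12-diylidenebis(triphenyl-λ5-phosphane), the bis-ylide Ph3P=CH(CH2)10CH=PPh3 | c1ccc(cc1)P(=CCCCCCCCCCCC=P(c1ccccc1)(c1ccccc1)c1ccccc1)(c1ccccc1)c1ccccc1 | intermediate (not isolated)
6 | (1Z,13Z)-1,14-bis[3,5-bis(benzyloxy)phenyl]tetradeca-1,13-diene | c1ccc(cc1)COc1cc(OCc2ccccc2)cc(/C=C\CCCCCCCCCC/C=C\c2cc(OCc3ccccc3)cc(OCc3ccccc3)c2)c1 | intermediate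
7 | 1,14-bis[3,5-bis(benzyloxy)phenyl]tetradecane | c1ccc(cc1)COc1cc(OCc2ccccc2)cc(CCCCCCCCCCCCCCc2cc(OCc3ccccc3)cc(OCc3ccccc3)c2)c1 | intermediate (not isolated)
8 | bisnorstriatol, 5,5'-(tetradecane-1,14-diyl)bis(benzene-1,3-diol) | Oc1cc(O)cc(CCCCCCCCCCCCCCc2cc(O)cc(O)c2)c1 | target

## Step count and risk

Total step count: 3. Longest linear sequence: 3 steps (1 to 3 to 6 to 8).

**Step 2 (key step).** The most likely failure is incomplete olefination at the second terminus. The dicationic salt 3 is sparingly soluble in THF and hygroscopic, so deprotonation may be incomplete or part of the ylide may be protonated again. The chain would then end in a phosphonium or phosphine oxide group in place of the second aryl alkene.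

The fallback makes the same two bonds by carbonyl addition instead of olefination. It sets out from 1. Magnesium turnings in THF convert 1 into the bis-Grignard reagent dodecane-1,12-diylbis(magnesium bromide) F1. Addition of F1 to aldehyde 4 (2.2 equiv, THF, 0 °C) and aqueous work-up should give 1,14-bis[3,5-bis(benzyloxy)phenyl]tetradecane-1,14-diol F2 as a mixture of diastereomers. Hydrogenolysis of F2 (H2, 10% Pd/C, EtOH–AcOH, catalytic HClO4) should cleave the two benzylic C–OH bonds together with the four benzyl ethers. The fallback comes back to the route at 8.

**Step 3.** The most likely failure is stalling of the hydrogenolysis after the alkenes are saturated. Four O-benzyl cleavages are needed on one molecule, phosphorus- or bromide-containing residues carried over from step 2 can poison the palladium surface, and partly debenzylated intermediates may leave solution.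

The fallback changes the phenol mask, so that no hydrogenolysis is required. It sets out from 3. The bis-ylide 5 is generated as in step 2 and treated with two equivalents of 3,5-dimethoxybenzaldehyde F3 to give (1Z,13Z)-1,14-bis(3,5-dimethoxyphenyl)tetradeca-1,13-diene F4. Hydrogenation of F4 (H2, 10% Pd/C, EtOAc, rt) should give 1,14-bis(3,5-dimethoxyphenyl)tetradecane F5. Treatment of F5 with BBr3 (6 equiv, CH2Cl2, −78 °C to rt) cleaves the four methyl ethers through the aryloxydibromoborane, the tetrakis(dibromoboryl) ether of bisnorstriatol F6, which is hydrolysed on aqueous work-up. The fallback comes back to the route at 8.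

**Step 1.** The most likely failure is a lagging second quaternisation together with retention of water or solvent by the hygroscopic bis-salt. The salt cannot be chromatographed, so mono-salt would act as a chain terminator and moisture would destroy ylide in step 2.

The fallback replaces the phosphorus-based olefination reagent by a sulfone (Julia–Kocienski olefination). It sets out from 1. S-Alkylation of 1-phenyl-1H-tetrazole-5-thiol with 1 (K2CO3, acetone, reflux) should give 1,12-bis[(1-phenyl-1H-tetrazol-5-yl)sulfanyl]dodecane F7. Oxidation (H2O2, catalytic (NH4)6Mo7O24, EtOH) should give 1,12-bis[(1-phenyl-1H-tetrazol-5-yl)sulfonyl]dodecane F8, a neutral compound that can be crystallised. Addition of KN(SiMe3)2 to a mixture of F8 and two equivalents of aldehyde 4 in DME at −60 °C should give (1E,13E)-1,14-bis[3,5-bis(benzyloxy)phenyl]tetradeca-1,13-diene F9. Under the conditions of step 3, F9 is hydrogenated to 7, where the fallback comes back to the route, and 7 goes on to 8 in the same flask.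

## Further compounds

F1 | step 2 | dodecane-1,12-diylbis(magnesium bromide) | Br[Mg]CCCCCCCCCCCC[Mg]Br
F2 | step 2 | 1,14-bis[3,5-bis(benzyloxy)phenyl]tetradecane-1,14-diol (mixture of diastereomers) | OC(CCCCCCCCCCCCC(O)c1cc(OCc2ccccc2)cc(OCc2ccccc2)c1)c1cc(OCc2ccccc2)cc(OCc2ccccc2)c1
F3 | step 3 | 3,5-dimethoxybenzaldehyde | COc1cc(C=O)cc(OC)c1
F4 | step 3 | (1Z,13Z)-1,14-bis(3,5-dimethoxyphenyl)tetradeca-1,13-diene | COc1cc(OC)cc(/C=C\CCCCCCCCCC/C=C\c2cc(OC)cc(OC)c2)c1
F5 | step 3 | 1,14-bis(3,5-dimethoxyphenyl)tetradecane | COc1cc(OC)cc(CCCCCCCCCCCCCCc2cc(OC)cc(OC)c2)c1
F6 | step 3 | tetrakis(dibromoboryl) ether of bisnorstriatol | BrB(Br)Oc1cc(OB(Br)Br)cc(CCCCCCCCCCCCCCc2cc(OB(Br)Br)cc(OB(Br)Br)c2)c1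
F7 | step 1 | 1,12-bis[(1-phenyl-1H-tetrazol-5-yl)sulfanyl]dodecane | c1ccc(cc1)-n1nnnc1SCCCCCCCCCCCCSc1nnnn1-c1ccccc1
F8 | step 1 | 1,12-bis[(1-phenyl-1H-tetrazol-5-yl)sulfonyl]dodecane | c1ccc(cc1)-n1nnnc1S(=O)(=O)CCCCCCCCCCCCS(=O)(=O)c1nnnn1-c1ccccc1
F9 | step 1 | (1E,13E)-1,14-bis[3,5-bis(benzyloxy)phenyl]tetradeca-1,13-diene | c1ccc(cc1)COc1cc(OCc2ccccc2)cc(/C=C/CCCCCCCCCC/C=C/c2cc(OCc3ccccc3)cc(OCc3ccccc3)c2)c1
A1 | alternative 1 | dimethyl 6,6'-(tetradecane-1,14-diyl)bis(2-hydroxy-4-methoxybenzoate) | COC(=O)c1c(O)cc(OC)cc1CCCCCCCCCCCCCCc1cc(OC)cc(O)c1C(=O)OC
A2 | alternative 1 | 1,3-dimethoxy-1-(trimethylsilyloxy)buta-1,3-diene | COC(=C)C=C(OC)O[Si](C)(C)C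
A3 | alternative 1 | dimethyl icosa-2,18-diynedioate | COC(=O)C#CCCCCCCCCCCCCCCC#CC(=O)OC
A4 | alternative 2 | 1,14-bis(3,5-dimethoxyphenyl)tetradec-7-yne | COc1cc(OC)cc(CCCCCCC#CCCCCCCc2cc(OC)cc(OC)c2)c1
A5 | alternative 2 | 1-(6-bromohexyl)-3,5-dimethoxybenzene | COc1cc(OC)cc(CCCCCCBr)c1
A6 | alternative 2 | acetylene | C#C
A7 | alternative 3 | 1,14-bis(3,5-dimethoxyphenyl)tetradecane (same compound as F5) | COc1cc(OC)cc(CCCCCCCCCCCCCCc2cc(OC)cc(OC)c2)c1
A8 | alternative 3 | 4-(3,5-dimethoxyphenyl)butylmagnesium bromide | COc1cc(OC)cc(CCCC[Mg]Br)c1
A9 | alternative 3 | 1,6-dibromohexane | BrCCCCCCBr
A10 | alternative 3 | dilithium tetrachlorocuprate, Li2CuCl4 | [Li+].[Li+].Cl[Cu-2](Cl)(Cl)Cl
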